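## The problem

Atom numbers are those of the acid and are kept for every intermediate: C1 is the carboxyl carbon on C2; ring A (cyclohexene) is C2–C3–C7–C8–C9–C10; ring B (cyclopentene) is C3–C4–C5–C6–C7; C4(Et)=C5, C6 carries methyl, C8(Et)=C9, and C10 carries ethyl and the (E)-styryl group C11=C12. The β face is the one that carries the C6 methyl group and 7-H; α is the other.

- Spiculoic acid B (27) is a trans-fused bicyclo[4.3.0]nonadiene: ring A and ring B share the C3–C7 bond, with 3-H on the α face and 7-H on the β face.
- Five contiguous stereocentres (C6, C7, C3, C2, C10) must be set. C2 (CH3 β, CO2H α) and C10 (ethyl β, styryl α) are adjacent quaternary carbons, and this pair is the core difficulty.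
- A relay of control is available. The C6 methyl group can send a new bond at C7 to the opposite face of the five-membered ring. C7 then favours the trans arrangement at C3. The trans ring fusion freezes ring A in one half-chair, in which C2 and C10 can be set by axial attack.
- The styrene and the two trisubstituted alkenes exclude strong acid late in the route (cation–alkene cyclisation, lactonisation of the γ,δ-unsaturated acid).
- The carboxyl group is neopentyl on both sides, so its ester cannot be expected to hydrolyse at the carbonyl carbon.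
- C3 is open to epimerisation whenever C2 or C4 is a carbonyl carbon, and C6 whenever it is γ to a conjugated carbonyl group.
- The enabling feature is that C8(Et)–C9–C10(Et) is the skeleton of heptan-4-one. With C9 as a ketone and a C10=C2 double bond, C10 is the α-carbon and C2 the β-carbon of an enone, so the two quaternary centres can come from one conjugate addition followed by trapping of the enolate.

## Retrosynthesis

**27 ⇒ 26.** The O–CH3 bond of methyl ester 26 is cut. C1 is carried as a methyl ester because dimethyl oxalate delivers it in that form. The forward reaction must attack the methyl group (SN2 dealkylation), not the shielded carbonyl carbon.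

**26 ⇒ 25 ⇒ 23.** The C4–ethyl bond is cut to alkenyl triflate 25 and from there to C4 ketone 23. Carrying the ethyl-substituted alkene from the start would remove the C4 oxygen that is needed to build ring B and to lithiate C3. In 23 the ketone can be enolised kinetically only toward the C5 methylene, because 3-H lies between the carbonyl and quaternary C2, so the C4=C5 position follows. The forward step is a coupling of an alkenyl triflate with EtMgBr that tolerates the ester.

**23 ⇒ 22 ⇒ 21 ⇒ 19.** The C9 oxygen is put back: ketal 22, enol triflate 21, ketone 19. C10 is quaternary, so the C9 ketone can enolise only toward C8 and its removal places C8=C9 without ambiguity. C9 is processed before C4 is unmasked, so that only one ketone is present at a time.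

**19 ⇒ 14 + 17 (+ methyl).** The C2–CH3 and C10–C11 bonds are cut together. This leaves ene-keto ester 14 and (E)-styryl(phenyl)iodonium tetrafluoroborate 17. Forming the C2–C10 bond instead would require joining two fully substituted carbons, whereas here both quaternary centres grow on an existing ring. The precursor loses two stereocentres and the whole styrene. The forward reaction must add methyl to C2 on the β face and alkenylate the C9–C10 enolate on the α face.

**14 ⇒ 12 ⇒ 8 + 10 (from 9).** The C10=C2 bond (aldol condensation) and the C7–C8 bond (conjugate addition) are cut: a Robinson annulation of heptan-4-one (9), used as its silyl enol ether 10, onto alkenyl α-keto ester 8. Heptan-4-one is symmetrical, so there is no regiochemical question, and it supplies both ethyl groups and the C9 carbonyl. The conjugate addition must occur anti to the C6 methyl group, and C3 must end trans to C7.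

**8 ⇒ 5 + 6.** The C2–C3 bond is cut to vinyllithium 7 (from iodide 5) and dimethyl oxalate (6). The dioxolane at C4 protects the ketone and also makes the α-lithiated enone equivalent possible.

**5 ⇒ 4 ⇒ 3 ⇒ 2 ⇒ 1.** Ketalisation, α-iodination and elimination lead back to (R)-4-silyloxycyclopentenone 1. C6 is set by cuprate addition anti to the silyloxy group. Conjugate reduction of 3-methylcyclopent-2-enone followed by dehydrogenation was set aside: the enolate formed by conjugate reduction has its double bond toward the methyl-bearing carbon, so dehydrogenation would return the achiral enone.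

**17 ⇒ 15 + 16.** The C–I bond is cut to (E)-styrylboronic acid (15) and PhI(OAc)2 (16). The boron-to-iodine exchange retains the alkene geometry.

## Roads not taken

**Alternative 1: crossed photocycloaddition and de Mayo fragmentation.**
- Cut: C2–C3 and C9–C10.
- Forward step: irradiation near 350 nm of an enol ester whose C3=C9 alkene is tethered through the ester to a C2=C10 enoate. It gives the spiro 2-oxabicyclo[2.1.1]hexan-3-one A1. Lactone opening and retro-aldol cleavage of the temporary C3–C9 bond would follow.
- Merits: both bonds to the quaternary carbons form intramolecularly, which is less sensitive to congestion than an intermolecular addition. The bicycle fixes the relation between C2 and C10. In this respect it is better than the chosen plan, which needs two separate face selections.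
- Weak points: esters prefer the extended conformation, which keeps the two alkenes apart. The tetrasubstituted enoate can lose its geometry in the biradical, so C10 is not secure. No ring of the target closes: ring A, the styrene (from CH2OSi) and C3 (by protonation next to the C4 ketone) all remain to be made after A1.
- Comparison: the chosen plan sets against this a ring A that arrives complete from heptan-4-one, a styrene introduced in one bond-forming event, and a shorter end game.

**Alternative 2: desymmetrising ring-closing metathesis.**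
- Cut: C8=C9.
- Forward step: the chiral hexavalent molybdenum alkylidene Mo(=N-2,6-iPr2C6H3)(=CHCMe2Ph)(3,3'-di-tert-butyl-5,5',6,6'-tetramethylbiphenyl-2,2'-diolate) selects one of two vinyl groups on C10 and closes ring A to A2, the 10-vinyl analogue of the methyl ester.
- Merits: the reaction class is better precedented than the chosen key step. C10 is set by the catalyst, so the ligand enantiomer offers a choice that substrate control does not.
- Weak points: the substrate already contains the C2–C10 bond between two fully substituted carbons, so the hardest bond is moved into the substrate synthesis. The two vinyl groups are diastereotopic in a chiral substrate (matched or mismatched). The ring closure makes a trisubstituted alkene next to a quaternary carbon. A2 still needs phenyl on the remaining vinyl group.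
- Comparison: the chosen plan sets against this the fact that its key step itself creates both quaternary centres.

**Alternative 3: rhodium hydroacylation closing ring B last.**
- Cut: C4–C5.
- Forward step: cationic monovalent rhodium, [Rh(BINAP)]ClO4, inserts into the C4 aldehyde C–H bond, delivers hydride to C6 of an isopropenyl group on C7 and closes the cyclopentanone A3. A3 is the same compound as 23 of the chosen route.
- Merits: a known, atom-economic catalytic reaction forms ring B and C6 in one step without a chiral-pool cyclopentenone. In economy for ring B it is as good as or better than the chosen plan.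
- Weak points: C2, C10, C3 and C7 must all be set beforehand on a monocyclic cyclohexene that lacks the conformational lock of ring B. The aldehyde sits on C3 next to quaternary C2, where it is hindered, epimerisable and prone to decarbonylation. A trans-fused five-membered ring must close with catalyst and substrate control in agreement.
- Comparison: the chosen plan sets against this the use of ring B from the first step as the anchor of the relay C6 → C7 → C3 → C2 → C10.

Key step: step 10

Remark: (R)-4-[(tert-butyldimethylsilyl)oxy]cyclopent-2-en-1-one, heptan-4-one, dimethyl oxalate, (E)-styrylboronic acid and PhI(OAc)2 are taken as commercial.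
Remark: C8 is sp2 in the target, so its configuration in 12–19 is immaterial; it is drawn as the epimer with the ethyl group equatorial (β).

## Route

Step 1
Reactants: 1 (R)-4-[(tert-butyldimethylsilyl)oxy]cyclopent-2-en-1-one
Product: 2 (3R,4R)-4-[(tert-butyldimethylsilyl)oxy]-3-methylcyclopentan-1-one
Conditions: Me2CuLi (MeLi, CuI), Et2O, –78 °C; aq. NH4Cl
Reagents that add atoms: lithium dimethylcuprate, [Li+].C[Cu-]C (made in the flask from methyllithium, [Li]C, and CuI)
Why: Cuprate conjugate addition to a 4-silyloxycyclopentenone; methyl enters anti to the silyloxy group, which sets the future C6 centre.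

Step 2
Reactants: 2 (3R,4R)-4-[(tert-butyldimethylsilyl)oxy]-3-methylcyclopentan-1-one
Product: 3 (R)-4-methylcyclopent-2-en-1-one
Conditions: DBU, CH2Cl2, 0 °C
Reagents that add atoms: none
Why: E1cB β-elimination of silanol from a β-silyloxy ketone; brief exposure at 0 °C should avoid γ-deprotonation, and the volatile enone is carried on as a solution.

Step 3
Reactants: 3 (R)-4-methylcyclopent-2-en-1-one
Product: 4 (R)-2-iodo-4-methylcyclopent-2-en-1-one
Conditions: I2, pyridine, CH2Cl2, 0 °C to rt
Reagents that add atoms: iodine, II
Why: α-Iodination of an enone by pyridine conjugate addition, iodination of the enolate and elimination; C6 is not involved.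

Step 4
Reactants: 4 (R)-2-iodo-4-methylcyclopent-2-en-1-one
Product: 5 (R)-6-iodo-8-methyl-1,4-dioxaspiro[4.4]non-6-ene
Conditions: (Me3SiOCH2)2, Me3SiOTf (cat.), CH2Cl2, –78 to –20 °C
Reagents that add atoms: 1,2-bis(trimethylsilyloxy)ethane, C[Si](C)(C)OCCO[Si](C)(C)C
Why: Silyl-triflate-catalysed aprotic ketalisation; the kinetic, non-protic conditions should leave the alkene in place and C6 untouched.

Step 5
Reactants: 5 (R)-6-iodo-8-methyl-1,4-dioxaspiro[4.4]non-6-ene; 6 dimethyl oxalate
Product: 8 methyl 2-[(8R)-8-methyl-1,4-dioxaspiro[4.4]non-6-en-6-yl]-2-oxoacetate, via vinyllithium 7 (not isolated)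
Conditions: n-BuLi, THF, –78 °C; added to (CO2Me)2 (excess), THF, –78 °C; AcOH
Reagents that add atoms: none
Why: Iodine–lithium exchange gives the α-lithiated enone equivalent; mono-acylation by the oxalate stops at the keto ester because the tetrahedral lithium adduct persists at –78 °C.

Step 6
Reactants: 9 heptan-4-one
Product: 10 (Z)-(hept-3-en-4-yloxy)trimethylsilane
Conditions: Me3SiOTf, Et3N, CH2Cl2, 0 °C
Reagents that add atoms: trimethylsilyl trifluoromethanesulfonate, C[Si](C)(C)OS(=O)(=O)C(F)(F)F
Why: Soft enolisation and O-silylation of a symmetrical ketone; the enol ether geometry is immaterial because C8 is later sp2.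

Step 7
Reactants: 8 methyl 2-[(8R)-8-methyl-1,4-dioxaspiro[4.4]non-6-en-6-yl]-2-oxoacetate; 10 (Z)-(hept-3-en-4-yloxy)trimethylsilane
Product: 12 methyl 2-[(6S,7R,8R)-8-methyl-7-[(3R)-4-oxoheptan-3-yl]-1,4-dioxaspiro[4.4]nonan-6-yl]-2-oxoacetate, via silyl enol ether 11 (not isolated)
Conditions: Sc(OTf)3 (10 mol%), CH2Cl2, –78 to –40 °C; then AcOH, THF/H2O, 0 °C
Reagents that add atoms: none
Why: Mukaiyama–Michael addition to a β,γ-unsaturated α-keto ester activated by two-point binding of the 1,2-dicarbonyl unit; the enol ether attacks C7 anti to the adjacent C6 methyl group, C3 is set on protonation and can equilibrate to the all-trans cyclopentane, and the C8 epimers converge later.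

Step 8
Reactants: 12 methyl 2-[(6S,7R,8R)-8-methyl-7-[(3R)-4-oxoheptan-3-yl]-1,4-dioxaspiro[4.4]nonan-6-yl]-2-oxoacetate
Product: 14 methyl (3'R,3a'R,4'R,7a'S)-4',6'-diethyl-3'-methyl-5'-oxo-2',3',3a',4',5',7a'-hexahydrospiro[[1,3]dioxolane-2,1'-indene]-7'-carboxylate, via ketol 13 (not isolated)
Conditions: NaOMe (0.3 equiv), MeOH, 0 °C to rt
Reagents that add atoms: none
Why: Second half of the Robinson annulation: the C10 enolate closes ring A on the electrophilic C2 keto carbonyl (6-enolexo aldol) and E1cB loss of water gives the C10=C2 enone; C3 should be trans to C7 because the α-keto ester equilibrates to the all-trans cyclopentane before closure and is no longer next to a carbonyl in the ketol, and C8 settles with ethyl equatorial.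

Step 9
Reactants: 15 (E)-(2-phenylethenyl)boronic acid; 16 (diacetoxyiodo)benzene
Product: 17 (E)-(2-phenylethenyl)(phenyl)iodonium tetrafluoroborate
Conditions: BF3·OEt2, CH2Cl2, 0 °C; then sat. aq. NaBF4
Reagents that add atoms: sodium tetrafluoroborate, [Na+].F[B-](F)(F)F
Why: Boron-to-iodine exchange of an alkenylboronic acid with activated PhI(OAc)2, with retention of the E geometry, followed by anion metathesis.

Step 10
Reactants: 14 methyl (3'R,3a'R,4'R,7a'S)-4',6'-diethyl-3'-methyl-5'-oxo-2',3',3a',4',5',7a'-hexahydrospiro[[1,3]dioxolane-2,1'-indene]-7'-carboxylate; 17 (E)-(2-phenylethenyl)(phenyl)iodonium tetrafluoroborate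
Product: 19 methyl (3'R,3a'R,4'R,6'R,7'R,7a'S)-4',6'-diethyl-3',7'-dimethyl-5'-oxo-6'-[(E)-2-phenylethenyl]octahydrospiro[[1,3]dioxolane-2,1'-indene]-7'-carboxylate, via lithium enolate 18 (not isolated)
Conditions: Me2CuLi (MeLi, CuI; 1.3 equiv), Et2O, –78 to –20 °C; then 17 (excess), THF/DMPU, –78 °C to rt
Reagents that add atoms: lithium dimethylcuprate, [Li+].C[Cu-]C (made in the flask from methyllithium, [Li]C, and CuI)
Why: Proposed new method: cuprate conjugate addition with enolate trapping and α-alkenylation of enolates by alkenyl(aryl)iodonium salts are each known reaction types, but their one-flask union to build two adjacent quaternary carbons on a tetrasubstituted ene-keto ester is not; mechanistically the monovalent copper reagent complexes the electron-poor C10=C2 bond, bonds to C2 (the carbon β to the ketone, the stronger acceptor since the flanked ester is twisted out of conjugation) and reductively eliminates to give the C2–CH3 bond and lithium enolate 18, regiodefined at C9–C10. The enolate then exchanges a ligand on the trivalent iodine centre of 17 and the C10–C11 bond forms by ligand coupling with loss of iodobenzene, or, with the methylcopper left in the flask, through an alkenyl trivalent copper intermediate; either path keeps the E geometry and transfers the alkenyl group in preference to phenyl. No ring closes. C2 is set by the ring fusion: trans-fused ring B holds ring A in a single half-chair with 3-H axial on the α face, so the chair-like axial trajectory brings methyl to the β face, syn to 7-H. C10 is set by that new axial methyl group: the enolate reacts on its α face, antiperiplanar to the C2–CH3 bond and again axially, so that methyl and ethyl end cis and ester and styryl end cis. The step needs regioselectivity (C2 over C10), C- over O-alkenylation and two face selections, secured respectively by the ketone as the dominant acceptor, by the ligand-coupling mechanism and by the conformational lock. The cuprate excess is kept small and 17 is used in excess because residual methylcopper species consume the salt.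

Step 11
Reactants: 19 methyl (3'R,3a'R,4'R,6'R,7'R,7a'S)-4',6'-diethyl-3',7'-dimethyl-5'-oxo-6'-[(E)-2-phenylethenyl]octahydrospiro[[1,3]dioxolane-2,1'-indene]-7'-carboxylate
Product: 21 methyl (3'R,3a'S,6'R,7'R,7a'S)-4',6'-diethyl-3',7'-dimethyl-6'-[(E)-2-phenylethenyl]-5'-{[(trifluoromethyl)sulfonyl]oxy}-2',3',3a',6',7',7a'-hexahydrospiro[[1,3]dioxolane-2,1'-indene]-7'-carboxylate, via potassium enolate 20 (not isolated)
Conditions: KN(SiMe3)2, THF, –78 to 0 °C; then Comins' reagent, –78 °C to rt
Reagents that add atoms: N-(5-chloropyridin-2-yl)-1,1,1-trifluoro-N-[(trifluoromethyl)sulfonyl]methanesulfonamide (Comins' reagent), O=S(=O)(N(c1ccc(Cl)cn1)S(=O)(=O)C(F)(F)F)C(F)(F)F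
Why: Enol triflate formation; C10 is quaternary, so the only enolisable position is the axial 8-H and the C8=C9 position is fixed; the ester has no α-hydrogen.

Step 12
Reactants: 21 methyl (3'R,3a'S,6'R,7'R,7a'S)-4',6'-diethyl-3',7'-dimethyl-6'-[(E)-2-phenylethenyl]-5'-{[(trifluoromethyl)sulfonyl]oxy}-2',3',3a',6',7',7a'-hexahydrospiro[[1,3]dioxolane-2,1'-indene]-7'-carboxylate
Product: 22 methyl (3'R,3a'S,6'S,7'R,7a'S)-4',6'-diethyl-3',7'-dimethyl-6'-[(E)-2-phenylethenyl]-2',3',3a',6',7',7a'-hexahydrospiro[[1,3]dioxolane-2,1'-indene]-7'-carboxylate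
Conditions: Pd(OAc)2 (5 mol%), PPh3, n-Bu3N, HCO2H, DMF, 60 °C
Reagents that add atoms: none
Why: Palladium-catalysed formate reduction of an alkenyl triflate (oxidative addition to zerovalent palladium, formate exchange, decarboxylation, reductive elimination); the styrene and ester are inert.

Step 13
Reactants: 22 methyl (3'R,3a'S,6'S,7'R,7a'S)-4',6'-diethyl-3',7'-dimethyl-6'-[(E)-2-phenylethenyl]-2',3',3a',6',7',7a'-hexahydrospiro[[1,3]dioxolane-2,1'-indene]-7'-carboxylate
Product: 23 methyl (1R,3aS,4R,5S,7aS)-5,7-diethyl-1,4-dimethyl-3-oxo-5-[(E)-2-phenylethenyl]-2,3,3a,4,5,7a-hexahydro-1H-indene-4-carboxylate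
Conditions: PPTS, acetone/H2O, 60 °C
Reagents that add atoms: water, O
Why: Mild acid hydrolysis of the dioxolane; the weak acid should spare the alkenes and not enolise the ketone toward the shielded 3-H.

Step 14
Reactants: 23 methyl (1R,3aS,4R,5S,7aS)-5,7-diethyl-1,4-dimethyl-3-oxo-5-[(E)-2-phenylethenyl]-2,3,3a,4,5,7a-hexahydro-1H-indene-4-carboxylate
Product: 25 methyl (1S,3aS,4R,5S,7aS)-5,7-diethyl-1,4-dimethyl-5-[(E)-2-phenylethenyl]-3-{[(trifluoromethyl)sulfonyl]oxy}-3a,4,5,7a-tetrahydro-1H-indene-4-carboxylate, via potassium enolate 24 (not isolated)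
Conditions: KN(SiMe3)2, THF, –78 °C; then Comins' reagent, –78 to 0 °C
Reagents that add atoms: N-(5-chloropyridin-2-yl)-1,1,1-trifluoro-N-[(trifluoromethyl)sulfonyl]methanesulfonamide (Comins' reagent), O=S(=O)(N(c1ccc(Cl)cn1)S(=O)(=O)C(F)(F)F)C(F)(F)F
Why: Kinetic enolisation of the cyclopentanone at the open C5 methylene, not at the shielded ring-fusion 3-H, then O-sulfonylation; this places C4=C5 and removes the risk at C3.

Step 15
Reactants: 25 methyl (1S,3aS,4R,5S,7aS)-5,7-diethyl-1,4-dimethyl-5-[(E)-2-phenylethenyl]-3-{[(trifluoromethyl)sulfonyl]oxy}-3a,4,5,7a-tetrahydro-1H-indene-4-carboxylate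
Product: 26 methyl (1R,3aR,4R,5S,7aS)-3,5,7-triethyl-1,4-dimethyl-5-[(E)-2-phenylethenyl]-3a,4,5,7a-tetrahydro-1H-indene-4-carboxylate
Conditions: EtMgBr, Fe(acac)3 (5 mol%), THF/NMP, –30 to 0 °C
Reagents that add atoms: ethylmagnesium bromide, CC[Mg]Br
Why: Iron-catalysed cross-coupling of an alkenyl triflate with an alkyl Grignard reagent, fast at low temperature and tolerant of the hindered ester; the C4–ethyl bond forms on the existing C4=C5 alkene.

Step 16
Reactants: 26 methyl (1R,3aR,4R,5S,7aS)-3,5,7-triethyl-1,4-dimethyl-5-[(E)-2-phenylethenyl]-3a,4,5,7a-tetrahydro-1H-indene-4-carboxylate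
Product: 27 spiculoic acid B, (1R,3aR,4R,5S,7aS)-3,5,7-triethyl-1,4-dimethyl-5-[(E)-2-phenylethenyl]-3a,4,5,7a-tetrahydro-1H-indene-4-carboxylic acid
Conditions: NaSEt, DMF, 90 °C; then aq. NaH2PO4
Reagents that add atoms: none
Why: SN2 dealkylation of a hindered methyl ester by thiolate at the methyl carbon, which avoids the shielded carbonyl; no stereocentre is α-acidic and the weakly acidic work-up avoids lactonisation.

## Compound list

1 | (R)-4-[(tert-butyldimethylsilyl)oxy]cyclopent-2-en-1-one | O=C1C=C[C@H](O[Si](C)(C)C(C)(C)C)C1 | starting material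
2 | (3R,4R)-4-[(tert-butyldimethylsilyl)oxy]-3-methylcyclopentan-1-one | O=C1C[C@@H](C)[C@H](O[Si](C)(C)C(C)(C)C)C1 | intermediate
3 | (R)-4-methylcyclopent-2-en-1-one | O=C1C[C@@H](C)C=C1 | intermediate
4 | (R)-2-iodo-4-methylcyclopent-2-en-1-one | O=C1C[C@@H](C)C=C1I | intermediate
5 | (R)-6-iodo-8-methyl-1,4-dioxaspiro[4.4]non-6-ene | IC1=C[C@H](C)CC12OCCO2 | intermediate
6 | dimethyl oxalate | COC(=O)C(=O)OC | starting material
7 | [(8R)-8-methyl-1,4-dioxaspiro[4.4]non-6-en-6-yl]lithium (not isolated) | [Li]C1=C[C@H](C)CC12OCCO2 | intermediate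
8 | methyl 2-[(8R)-8-methyl-1,4-dioxaspiro[4.4]non-6-en-6-yl]-2-oxoacetate | COC(=O)C(=O)C1=C[C@H](C)CC12OCCO2 | intermediate
9 | heptan-4-one | CCCC(=O)CCC | starting material
10 | (Z)-(hept-3-en-4-yloxy)trimethylsilane | CC/C=C(/CCC)O[Si](C)(C)C | intermediate
11 | trimethylsilyl enol ether of 12 at C2–C3, enol ether geometry undefined (not isolated) | CCCC(=O)[C@H](CC)[C@H]1[C@H](C)CC2(OCCO2)C1=C(O[Si](C)(C)C)C(=O)OC | intermediate
12 | methyl 2-[(6S,7R,8R)-8-methyl-7-[(3R)-4-oxoheptan-3-yl]-1,4-dioxaspiro[4.4]nonan-6-yl]-2-oxoacetate | CCCC(=O)[C@H](CC)[C@H]1[C@H](C)CC2(OCCO2)[C@@H]1C(=O)C(=O)OC | intermediate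
13 | ketol: methyl (3'R,3a'R,4'R,7a'S)-4',6'-diethyl-7'-hydroxy-3'-methyl-5'-oxooctahydrospiro[[1,3]dioxolane-2,1'-indene]-7'-carboxylate, C2 and C10 undefined (not isolated) | CC[C@H]1C(=O)C(CC)C(O)(C(=O)OC)[C@@H]2[C@@H]1[C@H](C)CC23OCCO3 | intermediate
14 | methyl (3'R,3a'R,4'R,7a'S)-4',6'-diethyl-3'-methyl-5'-oxo-2',3',3a',4',5',7a'-hexahydrospiro[[1,3]dioxolane-2,1'-indene]-7'-carboxylate | CC[C@H]1C(=O)C(CC)=C(C(=O)OC)[C@@H]2[C@@H]1[C@H](C)CC23OCCO3 | intermediate
15 | (E)-(2-phenylethenyl)boronic acid | OB(O)/C=C/c1ccccc1 | starting material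
16 | (diacetoxyiodo)benzene | CC(=O)OI(OC(C)=O)c1ccccc1 | starting material
17 | (E)-(2-phenylethenyl)(phenyl)iodonium tetrafluoroborate | F[B-](F)(F)F.[I+](/C=C/c1ccccc1)c1ccccc1 | intermediate
18 | lithium C9–C10 enolate of the C2-methylated keto ester, 2-CH3 β (not isolated) | CC[C@H]1C([O-])=C(CC)[C@](C)(C(=O)OC)[C@@H]2[C@@H]1[C@H](C)CC23OCCO3.[Li+] | intermediate
19 | methyl (3'R,3a'R,4'R,6'R,7'R,7a'S)-4',6'-diethyl-3',7'-dimethyl-5'-oxo-6'-[(E)-2-phenylethenyl]octahydrospiro[[1,3]dioxolane-2,1'-indene]-7'-carboxylate | CC[C@H]1C(=O)[C@@](/C=C/c2ccccc2)(CC)[C@](C)(C(=O)OC)[C@@H]2[C@@H]1[C@H](C)CC23OCCO3 | intermediate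
20 | potassium C8–C9 enolate of 19 (not isolated) | CCC1=C([O-])[C@@](/C=C/c2ccccc2)(CC)[C@](C)(C(=O)OC)[C@@H]2[C@@H]1[C@H](C)CC23OCCO3.[K+] | intermediate
21 | methyl (3'R,3a'S,6'R,7'R,7a'S)-4',6'-diethyl-3',7'-dimethyl-6'-[(E)-2-phenylethenyl]-5'-{[(trifluoromethyl)sulfonyl]oxy}-2',3',3a',6',7',7a'-hexahydrospiro[[1,3]dioxolane-2,1'-indene]-7'-carboxylate | CCC1=C(OS(=O)(=O)C(F)(F)F)[C@@](/C=C/c2ccccc2)(CC)[C@](C)(C(=O)OC)[C@@H]2[C@@H]1[C@H](C)CC23OCCO3 | intermediate
22 | methyl (3'R,3a'S,6'S,7'R,7a'S)-4',6'-diethyl-3',7'-dimethyl-6'-[(E)-2-phenylethenyl]-2',3',3a',6',7',7a'-hexahydrospiro[[1,3]dioxolane-2,1'-indene]-7'-carboxylate | CCC1=C[C@@](/C=C/c2ccccc2)(CC)[C@](C)(C(=O)OC)[C@@H]2[C@@H]1[C@H](C)CC23OCCO3 | intermediate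
23 | methyl (1R,3aS,4R,5S,7aS)-5,7-diethyl-1,4-dimethyl-3-oxo-5-[(E)-2-phenylethenyl]-2,3,3a,4,5,7a-hexahydro-1H-indene-4-carboxylate | CCC1=C[C@@](/C=C/c2ccccc2)(CC)[C@](C)(C(=O)OC)[C@@H]2[C@@H]1[C@H](C)CC2=O | intermediate
24 | potassium C4–C5 enolate of 23 (not isolated) | CCC1=C[C@@](/C=C/c2ccccc2)(CC)[C@](C)(C(=O)OC)[C@@H]2[C@@H]1[C@H](C)C=C2[O-].[K+] | intermediate
25 | methyl (1S,3aS,4R,5S,7aS)-5,7-diethyl-1,4-dimethyl-5-[(E)-2-phenylethenyl]-3-{[(trifluoromethyl)sulfonyl]oxy}-3a,4,5,7a-tetrahydro-1H-indene-4-carboxylate | CCC1=C[C@@](/C=C/c2ccccc2)(CC)[C@](C)(C(=O)OC)[C@@H]2[C@@H]1[C@H](C)C=C2OS(=O)(=O)C(F)(F)F | intermediate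
26 | methyl (1R,3aR,4R,5S,7aS)-3,5,7-triethyl-1,4-dimethyl-5-[(E)-2-phenylethenyl]-3a,4,5,7a-tetrahydro-1H-indene-4-carboxylate | CCC1=C[C@@](/C=C/c2ccccc2)(CC)[C@](C)(C(=O)OC)[C@H]2C(CC)=C[C@@H](C)[C@H]12 | intermediate
27 | spiculoic acid B, (1R,3aR,4R,5S,7aS)-3,5,7-triethyl-1,4-dimethyl-5-[(E)-2-phenylethenyl]-3a,4,5,7a-tetrahydro-1H-indene-4-carboxylic acid | CCC1=C[C@@](/C=C/c2ccccc2)(CC)[C@](C)(C(=O)O)[C@H]2C(CC)=C[C@@H](C)[C@H]12 | target

## Step count and risks

Total: 16 steps. Longest linear sequence: 14 steps (1–5, 7, 8, 10–16); steps 6 and 9 prepare the two coupling partners.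

**Step 10 (key step, proposed new method).**
- What may go wrong: the congested tetrasubstituted alkene may be reduced by electron transfer or not react at all instead of accepting methyl. The basic, hindered enolate may be protonated, or may deprotonate the salt (α-elimination to a carbene and on to phenylacetylene), instead of coupling at carbon. Attack at C2 may lose its face preference, because the axial β trajectory passes the dioxolane.
- Fallback with known chemistry, from 14 back to 19: Me2CuLi in the presence of Me3SiCl (silyl-accelerated conjugate addition) gives silyl enol ether F1. A Mukaiyama aldol addition of F1 to phenylacetaldehyde (BF3·OEt2, CH2Cl2, –78 °C) makes the C10–C11 bond on the same α face and gives β-hydroxy ketone F2. Dehydration with Burgess reagent can run only toward the benzylic C12, since C10 is quaternary, and gives the (E)-styryl ketone 19.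

**Step 7.**
- What may go wrong: Lewis-acid opening of the allylic dioxolane, or insufficient face selectivity at C7 with the hindered trisubstituted enol ether.
- Fallback, from 9 and 8 back to 12: heptan-4-one is converted with pyrrolidine and TiCl4 into the enamine (E)-1-(hept-3-en-4-yl)pyrrolidine F3. F3 adds to 8 without acid or base (Stork enamine conjugate addition through a dihydropyran aminal). Buffered aqueous AcOH then releases 12.

**Step 8.**
- What may go wrong: loss of the trans ring fusion, because the minor cis diketone cyclises faster or because methoxide removes the γ-hydrogen 3-H of the product (epimerisation or deconjugation).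
- Fallback, from 12 back to 14: the aldol closure is run with catalytic DBU in CH2Cl2 at 0 °C and stopped at ketol 13, which is isolated; in 13, C3 is no longer next to a carbonyl group. A separate dehydration with SOCl2/pyridine at 0 °C (chlorosulfite, loss of the acidic 10-H) then gives 14 without exposure to alkoxide. No new compound arises.

**Step 11.**
- What may go wrong: incomplete deprotonation of the tertiary 8-H, or slow O-sulfonylation of an enolate flanked by quaternary C10.
- Fallback, from 19 back to 22 without any enolate: NaBH4/CeCl3·7H2O in MeOH reduces the C9 ketone to alcohol F4. Its xanthate F5 (NaH, CS2, MeI) is pyrolysed (Chugaev syn elimination). The elimination can take only 8-H because C10 bears no hydrogen, and gives 22. If the carbinol epimer has 9-OH anti to 8-H, POCl3/pyridine anti elimination of F4 serves instead.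

**Step 16.**
- What may go wrong: slow dealkylation of the deeply buried ester and thermal degradation of the diene at the temperature needed.
- Fallback, from 26 back to 27: LiAlH4 in THF reduces the ester to neopentyl alcohol F6. Dess–Martin periodinane gives aldehyde F7. Pinnick oxidation (NaClO2, NaH2PO4, 2-methylbut-2-ene) gives 27.

## Further compounds

F1 | step 10 | trimethylsilyl enol ether (C9–C10) of the C2-methylated keto ester | CC[C@H]1C(O[Si](C)(C)C)=C(CC)[C@](C)(C(=O)OC)[C@@H]2[C@@H]1[C@H](C)CC23OCCO3
F2 | step 10 | β-hydroxy ketone with 1-hydroxy-2-phenylethyl on C10 (carbinol centre undefined) | CC[C@H]1C(=O)[C@@](C(O)Cc2ccccc2)(CC)[C@](C)(C(=O)OC)[C@@H]2[C@@H]1[C@H](C)CC23OCCO3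
F3 | step 7 | (E)-1-(hept-3-en-4-yl)pyrrolidine | CC/C=C(\CCC)N1CCCC1
F0 | step 8 | none | none
F4 | step 11 | C9 alcohol from 19 (9-OH α) | CC[C@H]1[C@H](O)[C@@](/C=C/c2ccccc2)(CC)[C@](C)(C(=O)OC)[C@@H]2[C@@H]1[C@H](C)CC23OCCO3
F5 | step 11 | S-methyl xanthate of F4 | CC[C@H]1[C@H](OC(=S)SC)[C@@](/C=C/c2ccccc2)(CC)[C@](C)(C(=O)OC)[C@@H]2[C@@H]1[C@H](C)CC23OCCO3
F6 | step 16 | primary alcohol (CH2OH in place of CO2Me of 26) | CCC1=C[C@@](/C=C/c2ccccc2)(CC)[C@](C)(CO)[C@H]2C(CC)=C[C@@H](C)[C@H]12
F7 | step 16 | aldehyde (CHO in place of CO2Me of 26) | CCC1=C[C@@](/C=C/c2ccccc2)(CC)[C@](C)(C=O)[C@H]2C(CC)=C[C@@H](C)[C@H]12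
A1 | alternative 1 | spiro 2-oxabicyclo[2.1.1]hexan-3-one photoadduct | O=C1C[C@@H](C)[C@H](C2(CC)SCCCS2)[C@]13[C@@H]4OC(=O)[C@@]3(C)[C@@]4(CC)CO[Si](C)(C)C(C)(C)C
A2 | alternative 2 | 10-vinyl analogue of spiculoic acid B methyl ester | CCC1=C[C@@](C=C)(CC)[C@](C)(C(=O)OC)[C@H]2C(CC)=C[C@@H](C)[C@H]12
A3 | alternative 3 | trans-fused C4 ketone lacking the C4 ethyl group (identical with 23) | CCC1=C[C@@](/C=C/c2ccccc2)(CC)[C@](C)(C(=O)OC)[C@H]2C(=O)C[C@@H](C)[C@H]12
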